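At early times the target is a small correction on a large stock of starting material, so the target column can be reckoned by itself and subtracted from the charge.

| setting | south-east | north-east | elm | ash |
|---|---|---|---|---|
| starting material | 0.13 M | 0.52 M | 0.26 M | 0.26 M |
| reagent | 0.26 M (in portions, 2) | 0.26 M (in portions, 2) | 0.260 M (in portions, 2) | 0.260 M (in portions, 2) |
| remark | run made earlier; portions every 6.0 min | run made earlier; portions every 6.0 min | the portions of reagent follow each other after 6.0 min, the first at the start | the portions of reagent follow each other after 6.0 min, the first at the start |
| time |  |  | 12 min | 20 min |

| run | time / min | target / % | starting material / % |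
|---|---|---|---|
| south-east | 1.00 | 1.4 | 99.8 |
| south-east | 2.00 | 2.5 | 97.9 |
| south-east | 3.00 | 3.1 | 97.5 |
| south-east | 6.00 | 6.1 | 93.2 |
| south-east | 12.0 | 13.9 | 85.3 |
| north-east | 1.00 | 1.6 | 98.4 |
| north-east | 3.00 | 3.8 | 96.9 |
| north-east | 6.00 | 6.3 | 94.4 |
| north-east | 8.00 | 8.9 | 90.7 |
| north-east | 12.0 | 13.3 | 86.7 |

(readings scatter by 0.5 percentage points)

- which of these there is most of at the end, counted by the starting material in it, elm (starting material / target)
- which of these there is most of at the end, counted by the starting material in it, ash (starting material / target)
- the largest of these amounts at the end, in percent of the starting material charged, elm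
- the largest of these amounts at the end, in percent of the starting material charged, ash

Read the first rows. After 1.00 min, south-east holds 1.4 % target and north-east 1.6 %, although north-east has 4.00 times the starting material. The percent pace therefore does not depend on starting material within the scatter of 0.5 percentage points, which means first order in it.

Both runs start on one portion, 0.130 M of reagent. Taking first order in reagent as well, the mean early pace divided by that portion gives the pace per molar of reagent, the second-order rate constant, read here as 0.115 L mol⁻¹ min⁻¹.

Now read the last rows. If the reagent simply stayed as charged, this constant would give 27.0 % target at 12.0 min, but the two runs average 13.6 %, so the mean reagent over these runs reads as about half of what was assumed. South-east made 0.0181 M of target from 0.26 M of reagent, which is far less, so this reckoning takes the reagent to be leaving by some other route.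

The north-east pace from 8.00 min to 12.0 min reads as about 0.110 M of reagent, less than a fresh portion. The mean target after 6.00 min, the yield of one fresh portion, is 6.20 %.

The reckoning made here takes 86.4 % starting material for elm. For ash it subtracts about one portion's yield over the further time, giving 80.2 %.

The forecast names starting material for elm and starting material for ash, with 86 % and 77.5 %, on “a low order in reagent, around one half, or saturation”. Its ash figure lies 2.7 points below the reckoning above.

Elm ends at 85.7 % starting material and ash at 80.4 % starting material, and ash stands 2.9 points above the forecast.

2 reagent → self-condensation product (k = 0.00560 L mol⁻¹ s⁻¹); crystals ⇌ by-product, rate k2*(cs2 - [by-product]) while solid is left; crystals form when [by-product] > cs2 (solubility = 0.150 M, k = 0.0710 s⁻¹); starting material + reagent ⇌ target + by-product (K = 40.0, k = 0.00180 L mol⁻¹ s⁻¹) Through the pace per molar, the fall between them asks for a mean reagent of 0.0691 M, which lies between 0.0997 M at 12.0 min and 0.0556 M at 20.0 min. The neighbour of elm with 1.0 M of reagent ends at 69.2 % starting material, which asks for a mean of 0.266 M against 0.112 M in elm. Its charge is 3.85 times that of elm, its mean reagent 2.38 times, and 17 % of its reagent stands at the end.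

The earlier runs and the new flask were generated by integration on assumed constants, noise included.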